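**Retrosynthetic overview**
- Feature: ring A is fully substituted, with oxygen on C5 and C8 para to each other and C6–CH3 and C7–O between them, and it is fused through C4a=C8a to the 4-pyranone ring C. This is the p-alkoxyphenol pattern of a carbene benzannulation.
- Key disconnection (ring A, formed last): C5–C6, C7–C8 and C8–C8a by Dötz benzannulation. C5 is the carbene carbon of a 4-pyranon-3-yl(methoxy)carbene chromium complex, C8 one CO ligand, C6≡C7 is 1-(triisopropylsilyloxy)prop-1-yne, and C4a=C8a is the pyranone double bond.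
- Carbene complex: from the pyranone-3-carbonyl chloride and K2Cr(CO)5, then O-methylation, so that no metalated 4-pyranone is needed.
- Ring C (formed first; ring B is bought): γ-aroylation of the enaminone of methyl 4-methoxyacetoacetate with 4-methoxybenzoyl chloride, then acid cyclisation (O1–C8a bond).
- End game: methylate 8-OH, cleave the chelated 5-OMe with BCl3, remove the silyl group.

Key step: step 7

Assumption: the target has no stereocentre; enaminones 3 and 5 are written without alkene geometry because the push-pull double bond equilibrates and is consumed in the cyclisation.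

**Step 1**
Reactants: 1 methyl 4-methoxy-3-oxobutanoate; 2 N,N-dimethylformamide dimethyl acetal
Product: 3 methyl 2-[(dimethylamino)methylidene]-4-methoxy-3-oxobutanoate
Conditions: 2 (1.1 equiv), toluene, rt → 50 °C
Reagents that add atoms: none
Why: Knoevenagel-type condensation of the doubly activated C2 methylene with the amide acetal should give the push-pull enaminone with loss of two methanol.

**Step 2**
Reactants: 3 methyl 2-[(dimethylamino)methylidene]-4-methoxy-3-oxobutanoate; 4 4-methoxybenzoyl chloride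
Product: 6 methyl 5-methoxy-6-(4-methoxyphenyl)-4-oxo-4H-pyran-3-carboxylate, via acylated enaminone 5 (not isolated)
Conditions: LiN(SiMe3)2 (2.2 equiv), THF, −78 °C; then 3 M HCl, Et2O, rt
Reagents that add atoms: none
Why: Claisen-type C-acylation of the γ-dienolate at the methoxy-bearing carbon, then acid-promoted 6-endo addition–elimination of the aroyl enol oxygen onto the enaminone carbon with loss of dimethylamine, is the standard enaminone/acid chloride synthesis of 4-pyranone-3-carboxylates.

**Step 3**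
Reactants: 6 methyl 5-methoxy-6-(4-methoxyphenyl)-4-oxo-4H-pyran-3-carboxylate
Product: 7 5-methoxy-6-(4-methoxyphenyl)-4-oxo-4H-pyran-3-carboxylic acid
Conditions: 6 M HCl, AcOH, 90 °C
Reagents that add atoms: water, O
Why: Acid-catalysed ester hydrolysis (AAC2) avoids hydroxide, which would open the pyranone by conjugate addition, and aqueous HCl leaves the methyl ethers intact.

**Step 4**
Reactants: 7 5-methoxy-6-(4-methoxyphenyl)-4-oxo-4H-pyran-3-carboxylic acid
Product: 8 5-methoxy-6-(4-methoxyphenyl)-4-oxo-4H-pyran-3-carbonyl chloride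
Conditions: (COCl)2 (1.2 equiv), DMF (cat.), CH2Cl2, 0 °C → rt; used crude
Reagents that add atoms: oxalyl chloride, ClC(=O)C(=O)Cl
Why: Vilsmeier-catalysed acid chloride formation should be clean because the vinylogous-ester carbonyl of the pyranone is too weak a nucleophile to compete at this temperature.

**Step 5**
Reactants: 8 5-methoxy-6-(4-methoxyphenyl)-4-oxo-4H-pyran-3-carbonyl chloride; 9 chromium hexacarbonyl
Product: 12 pentacarbonyl{methoxy[5-methoxy-6-(4-methoxyphenyl)-4-oxo-4H-pyran-3-yl]methylidene}chromium, via dipotassium pentacarbonylchromate 10 (not isolated), via potassium acyl chromate 11 (not isolated)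
Conditions: Cr(CO)6, KC8 (2.2 equiv), THF, −78 °C; then 8, −78 → 0 °C; then Me3OBF4 (1.05 equiv), CH2Cl2, 0 °C
Reagents that add atoms: trimethyloxonium tetrafluoroborate, C[O+](C)C.F[B-](F)(F)F
Why: Semmelhack–Hegedus carbene synthesis, in which K2Cr(CO)5 substitutes the acyl chloride and the resulting acyl chromate is O-methylated (Fischer alkylation), should reach the carbene complex without a 3-lithio-4-pyranone that would ring-open or add to itself.

**Step 6**
Reactants: 13 ethyl acetate
Product: 16 1-(triisopropylsilyloxy)prop-1-yne, via lithium dibromoenolate 14 (not isolated), via lithium propynolate 15 (not isolated)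
Conditions: CH2Br2, lithium 2,2,6,6-tetramethylpiperidide, THF, −78 °C; 13; LiN(SiMe3)2; n-BuLi, −78 → 0 °C; then i-Pr3SiCl, −78 °C → rt
Reagents that add atoms: dibromomethane, BrCBr; chlorotriisopropylsilane, CC(C)[Si](Cl)(C(C)C)C(C)C
Why: Kowalski ester homologation stopped at the ynolate (addition of dibromomethyllithium, bromine–lithium exchange on the dibromoketone enolate, carbenoid 1,2-shift), with the bulky silyl chloride trapping the ynolate on oxygen.

**Step 7**
Reactants: 12 pentacarbonyl{methoxy[5-methoxy-6-(4-methoxyphenyl)-4-oxo-4H-pyran-3-yl]methylidene}chromium; 16 1-(triisopropylsilyloxy)prop-1-yne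
Product: 18 8-hydroxy-3,5-dimethoxy-2-(4-methoxyphenyl)-6-methyl-7-(triisopropylsilyloxy)-4H-chromen-4-one, via chromium tricarbonyl arene complex 17 (not isolated)
Conditions: 16 (1.5 equiv, slow addition), degassed THF, 50 °C; then air, CH2Cl2, rt
Reagents that add atoms: none
Why: Proposed new method: thermal loss of one CO from 12 lets the ynol ether insert into the Cr=C bond with its nucleophilic methyl-bearing carbon bonding to the carbene carbon (future C5), and CO then inserts at the new siloxy-substituted carbene carbon (C7) to give a chromium-bound dienylketene whose ketene carbon is C8. Ring A closes by 6π-electrocyclisation of that ketene carbon onto the pyranone CH (future C8a), and tautomerisation of the cyclohexadienone should give the chromium-complexed 8-phenol 17, which air frees without oxidising the hydroquinone monoether. The closest known reaction is the Dötz benzannulation of alkenyl(alkoxy)carbene chromium complexes with internal alkynes; neither a 4-pyranon-3-yl carbene nor a siloxyalkyne has been shown in it. No stereocentre is formed. The step needs methyl at C6 and silyloxy at C7, which both the polarisation of the ynol ether and the rule that the larger alkyne substituent ends beside the new hydroxyl dictate, and it needs six-ring over five-ring closure, which the alkenyl arm, the chromium centre, the donor solvent and the C8a–H that permits aromatisation favour. Slow addition of a small excess of alkyne limits [2+2] capture of the ketene by a second ynol ether.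

**Step 8**
Reactants: 18 8-hydroxy-3,5-dimethoxy-2-(4-methoxyphenyl)-6-methyl-7-(triisopropylsilyloxy)-4H-chromen-4-one
Product: 19 3,5,8-trimethoxy-2-(4-methoxyphenyl)-6-methyl-7-(triisopropylsilyloxy)-4H-chromen-4-one
Conditions: MeOH, PPh3, DIAD, THF, 0 °C → rt
Reagents that add atoms: methanol, CO
Why: Mitsunobu O-methylation of the single free phenol works without a metal base, so the triisopropylsilyl group should stay on O7 and not migrate to O8.

**Step 9**
Reactants: 19 3,5,8-trimethoxy-2-(4-methoxyphenyl)-6-methyl-7-(triisopropylsilyloxy)-4H-chromen-4-one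
Product: 20 5-hydroxy-3,8-dimethoxy-2-(4-methoxyphenyl)-6-methyl-7-(triisopropylsilyloxy)-4H-chromen-4-one
Conditions: BCl3 (1.5 equiv), CH2Cl2, −78 → 0 °C; then aq. NaHCO3
Reagents that add atoms: none
Why: Chelation-directed Lewis acid demethylation, in which BCl3 bridges the C4 carbonyl and the peri 5-OMe in a six-membered chelate and chloride removes that methyl group alone, should spare the 3-, 8- and 4'-methyl ethers.

**Step 10**
Reactants: 20 5-hydroxy-3,8-dimethoxy-2-(4-methoxyphenyl)-6-methyl-7-(triisopropylsilyloxy)-4H-chromen-4-one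
Product: 21 5,7-dihydroxy-3,8-dimethoxy-2-(4-methoxyphenyl)-6-methyl-4H-chromen-4-one (target)
Conditions: Bu4NF (1.1 equiv), AcOH (1.5 equiv), THF, 0 °C
Reagents that add atoms: none
Why: Fluoride-mediated desilylation of the aryl silyl ether, buffered with acetic acid, should release the 7-hydroxyl without affecting the rest of the flavone.

**Compound list**
1 | methyl 4-methoxy-3-oxobutanoate | COCC(=O)CC(=O)OC | starting material
2 | N,N-dimethylformamide dimethyl acetal | COC(OC)N(C)C | starting material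
3 | methyl 2-[(dimethylamino)methylidene]-4-methoxy-3-oxobutanoate | COCC(=O)C(=CN(C)C)C(=O)OC | intermediate
4 | 4-methoxybenzoyl chloride | COc1ccc(C(=O)Cl)cc1 | starting material
5 | methyl 2-[(dimethylamino)methylidene]-4-methoxy-5-(4-methoxyphenyl)-3,5-dioxopentanoate (not isolated) | COC(=O)C(=CN(C)C)C(=O)C(OC)C(=O)c1ccc(OC)cc1 | intermediate
6 | methyl 5-methoxy-6-(4-methoxyphenyl)-4-oxo-4H-pyran-3-carboxylate | COC(=O)c1coc(-c2ccc(OC)cc2)c(OC)c1=O | intermediate
7 | 5-methoxy-6-(4-methoxyphenyl)-4-oxo-4H-pyran-3-carboxylic acid | OC(=O)c1coc(-c2ccc(OC)cc2)c(OC)c1=O | intermediate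
8 | 5-methoxy-6-(4-methoxyphenyl)-4-oxo-4H-pyran-3-carbonyl chloride | ClC(=O)c1coc(-c2ccc(OC)cc2)c(OC)c1=O | intermediate
9 | chromium hexacarbonyl, Cr(CO)6 | O=C=[Cr](=C=O)(=C=O)(=C=O)(=C=O)=C=O | starting material
10 | dipotassium pentacarbonylchromate, K2Cr(CO)5 (not isolated) | [K+].[K+].O=C=[Cr-2](=C=O)(=C=O)(=C=O)=C=O | intermediate
11 | potassium pentacarbonyl{[5-methoxy-6-(4-methoxyphenyl)-4-oxo-4H-pyran-3-yl]carbonyl}chromate (not isolated) | [K+].[O-]C(c1coc(-c2ccc(OC)cc2)c(OC)c1=O)=[Cr](=C=O)(=C=O)(=C=O)(=C=O)=C=O | intermediate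
12 | pentacarbonyl{methoxy[5-methoxy-6-(4-methoxyphenyl)-4-oxo-4H-pyran-3-yl]methylidene}chromium | COC(c1coc(-c2ccc(OC)cc2)c(OC)c1=O)=[Cr](=C=O)(=C=O)(=C=O)(=C=O)=C=O | intermediate
13 | ethyl acetate | CCOC(C)=O | starting material
14 | lithium 1,1-dibromoprop-1-en-2-olate (not isolated) | [Li+].CC([O-])=C(Br)Br | intermediate
15 | lithium prop-1-yn-1-olate (not isolated) | [Li+].CC#C[O-] | intermediate
16 | 1-(triisopropylsilyloxy)prop-1-yne | CC#CO[Si](C(C)C)(C(C)C)C(C)C | intermediate
17 | tricarbonyl(eta-6-arene)chromium complex of 18, chromium bound to the six carbons of ring A; SMILES gives arene and Cr(CO)3 as dot-joined parts (not isolated) | COc1ccc(-c2oc3c(O)c(O[Si](C(C)C)(C(C)C)C(C)C)c(C)c(OC)c3c(=O)c2OC)cc1.O=C=[Cr](=C=O)=C=O | intermediate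
18 | 8-hydroxy-3,5-dimethoxy-2-(4-methoxyphenyl)-6-methyl-7-(triisopropylsilyloxy)-4H-chromen-4-one | COc1ccc(-c2oc3c(O)c(O[Si](C(C)C)(C(C)C)C(C)C)c(C)c(OC)c3c(=O)c2OC)cc1 | intermediate
19 | 3,5,8-trimethoxy-2-(4-methoxyphenyl)-6-methyl-7-(triisopropylsilyloxy)-4H-chromen-4-one | COc1ccc(-c2oc3c(OC)c(O[Si](C(C)C)(C(C)C)C(C)C)c(C)c(OC)c3c(=O)c2OC)cc1 | intermediate
20 | 5-hydroxy-3,8-dimethoxy-2-(4-methoxyphenyl)-6-methyl-7-(triisopropylsilyloxy)-4H-chromen-4-one | COc1ccc(-c2oc3c(OC)c(O[Si](C(C)C)(C(C)C)C(C)C)c(C)c(O)c3c(=O)c2OC)cc1 | intermediate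
21 | 5,7-dihydroxy-3,8-dimethoxy-2-(4-methoxyphenyl)-6-methyl-4H-chromen-4-one | COc1ccc(-c2oc3c(OC)c(O)c(C)c(O)c3c(=O)c2OC)cc1 | target

**Step count**
Total steps: 10. Longest linear sequence: 9 (steps 1–5 and 7–10); step 6 is the side branch.

**Steps most likely to fail**

Step 7 (key step). After alkyne insertion the complex may close a five-membered ring without CO insertion, the ketene may be captured by a second ynol ether, or the ynol ether may be consumed by silyl transfer before it inserts; in each case ring A would not form. The fallback uses known chemistry, sets out from 4 and comes back to the route at 21. Per-O-aroylation of 1-(2,4,6-trihydroxyphenyl)-2-methoxyethan-1-one F1 with 4 (pyridine) gives 2-(methoxyacetyl)benzene-1,3,5-triyl tris(4-methoxybenzoate) F2. Baker–Venkataraman rearrangement (KOH, pyridine, 50 °C) gives 1-[2-hydroxy-4,6-bis(4-methoxybenzoyloxy)phenyl]-2-methoxy-3-(4-methoxyphenyl)propane-1,3-dione F3, and HCl in methanol at reflux cyclodehydrates it and removes the two remaining aroyl groups to give 5,7-dihydroxy-3-methoxy-2-(4-methoxyphenyl)-4H-chromen-4-one F4. Benzylation of the non-chelated hydroxyl (BnBr, K2CO3, acetone) gives 7-(benzyloxy)-5-hydroxy-3-methoxy-2-(4-methoxyphenyl)-4H-chromen-4-one F5. Elbs persulfate oxidation (K2S2O8, aqueous KOH, pyridine) places oxygen para to the 5-hydroxyl as potassium 7-(benzyloxy)-5-hydroxy-3-methoxy-2-(4-methoxyphenyl)-4-oxo-4H-chromen-8-yl sulfate F6, which aqueous HCl hydrolyses to 7-(benzyloxy)-5,8-dihydroxy-3-methoxy-2-(4-methoxyphenyl)-4H-chromen-4-one F7. Methylation of the non-chelated 8-hydroxyl alone (Me2SO4, 1 equiv, K2CO3, acetone) gives 7-(benzyloxy)-5-hydroxy-3,8-dimethoxy-2-(4-methoxyphenyl)-4H-chromen-4-one F8. Iodination at C6, the only free position of ring A (N-iodosuccinimide, DMF), gives 7-(benzyloxy)-5-hydroxy-6-iodo-3,8-dimethoxy-2-(4-methoxyphenyl)-4H-chromen-4-one F9. Suzuki–Miyaura methylation (trimethylboroxine, Pd(dppf)Cl2, K2CO3, dioxane, 90 °C) gives 7-(benzyloxy)-5-hydroxy-3,8-dimethoxy-2-(4-methoxyphenyl)-6-methyl-4H-chromen-4-one F10, and hydrogenolysis (H2, Pd/C, EtOAc) gives 21.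

Step 5. The chromate dianion may transfer an electron to the pyranone or add to its C2 faster than it substitutes the acyl chloride, or the oxonium salt may methylate the pyranone carbonyl. The fallback sets out from 7 and comes back at 12. Decarboxylation (Cu powder, quinoline, 180 °C) gives 3-methoxy-2-(4-methoxyphenyl)-4H-pyran-4-one F11. Iodination at the carbon alpha to the carbonyl (I2, (NH4)2Ce(NO3)6, MeCN) gives 5-iodo-3-methoxy-2-(4-methoxyphenyl)-4H-pyran-4-one F12. Iodine–lithium exchange (t-BuLi, 2 equiv, THF/Et2O, −100 °C) gives 5-lithio-3-methoxy-2-(4-methoxyphenyl)-4H-pyran-4-one F13, which is transferred at once onto Cr(CO)6 to give lithium pentacarbonyl{[5-methoxy-6-(4-methoxyphenyl)-4-oxo-4H-pyran-3-yl]carbonyl}chromate F14 (the classical Fischer route). Me3OBF4 converts this into 12.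

Step 8. The phenoxide of the betaine ion pair may take over the silyl group from O7 before methyl transfer, or the doubly flanked phenol may fail to react; the outcome would be the 7-O-methyl isomer or unchanged 18. The fallback sets out from 18 and comes back at 21. Bu4NF/AcOH in THF removes the silyl group to give 7,8-dihydroxy-3,5-dimethoxy-2-(4-methoxyphenyl)-6-methyl-4H-chromen-4-one F15. The more acidic 7-hydroxyl, conjugated with the C4 carbonyl, is benzylated selectively (BnBr, 1 equiv, KHCO3, DMF) to give 7-(benzyloxy)-8-hydroxy-3,5-dimethoxy-2-(4-methoxyphenyl)-6-methyl-4H-chromen-4-one F16. Methylation of the remaining hydroxyl (MeI, K2CO3, acetone) gives 7-(benzyloxy)-3,5,8-trimethoxy-2-(4-methoxyphenyl)-6-methyl-4H-chromen-4-one F17. BCl3 (CH2Cl2, −78 → 0 °C) then removes both the benzyl group and the chelated 5-O-methyl group to give 21.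

**Further compounds**
F1 | step 7 | 1-(2,4,6-trihydroxyphenyl)-2-methoxyethan-1-one | COCC(=O)c1c(O)cc(O)cc1O
F2 | step 7 | 2-(methoxyacetyl)benzene-1,3,5-triyl tris(4-methoxybenzoate) | COCC(=O)c1c(OC(=O)c2ccc(OC)cc2)cc(OC(=O)c2ccc(OC)cc2)cc1OC(=O)c1ccc(OC)cc1
F3 | step 7 | 1-[2-hydroxy-4,6-bis(4-methoxybenzoyloxy)phenyl]-2-methoxy-3-(4-methoxyphenyl)propane-1,3-dione | COc1ccc(C(=O)C(OC)C(=O)c2c(O)cc(OC(=O)c3ccc(OC)cc3)cc2OC(=O)c2ccc(OC)cc2)cc1
F4 | step 7 | 5,7-dihydroxy-3-methoxy-2-(4-methoxyphenyl)-4H-chromen-4-one | COc1ccc(-c2oc3cc(O)cc(O)c3c(=O)c2OC)cc1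
F5 | step 7 | 7-(benzyloxy)-5-hydroxy-3-methoxy-2-(4-methoxyphenyl)-4H-chromen-4-one | COc1ccc(-c2oc3cc(OCc4ccccc4)cc(O)c3c(=O)c2OC)cc1
F6 | step 7 | potassium 7-(benzyloxy)-5-hydroxy-3-methoxy-2-(4-methoxyphenyl)-4-oxo-4H-chromen-8-yl sulfate | [K+].COc1ccc(-c2oc3c(OS(=O)(=O)[O-])c(OCc4ccccc4)cc(O)c3c(=O)c2OC)cc1
F7 | step 7 | 7-(benzyloxy)-5,8-dihydroxy-3-methoxy-2-(4-methoxyphenyl)-4H-chromen-4-one | COc1ccc(-c2oc3c(O)c(OCc4ccccc4)cc(O)c3c(=O)c2OC)cc1
F8 | step 7 | 7-(benzyloxy)-5-hydroxy-3,8-dimethoxy-2-(4-methoxyphenyl)-4H-chromen-4-one | COc1ccc(-c2oc3c(OC)c(OCc4ccccc4)cc(O)c3c(=O)c2OC)cc1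
F9 | step 7 | 7-(benzyloxy)-5-hydroxy-6-iodo-3,8-dimethoxy-2-(4-methoxyphenyl)-4H-chromen-4-one | COc1ccc(-c2oc3c(OC)c(OCc4ccccc4)c(I)c(O)c3c(=O)c2OC)cc1
F10 | step 7 | 7-(benzyloxy)-5-hydroxy-3,8-dimethoxy-2-(4-methoxyphenyl)-6-methyl-4H-chromen-4-one | COc1ccc(-c2oc3c(OC)c(OCc4ccccc4)c(C)c(O)c3c(=O)c2OC)cc1
F11 | step 5 | 3-methoxy-2-(4-methoxyphenyl)-4H-pyran-4-one | COc1ccc(-c2occc(=O)c2OC)cc1
F12 | step 5 | 5-iodo-3-methoxy-2-(4-methoxyphenyl)-4H-pyran-4-one | COc1ccc(-c2occ(I)c(=O)c2OC)cc1
F13 | step 5 | 5-lithio-3-methoxy-2-(4-methoxyphenyl)-4H-pyran-4-one | [Li]c1coc(-c2ccc(OC)cc2)c(OC)c1=O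
F14 | step 5 | lithium pentacarbonyl{[5-methoxy-6-(4-methoxyphenyl)-4-oxo-4H-pyran-3-yl]carbonyl}chromate | [Li+].[O-]C(c1coc(-c2ccc(OC)cc2)c(OC)c1=O)=[Cr](=C=O)(=C=O)(=C=O)(=C=O)=C=O
F15 | step 8 | 7,8-dihydroxy-3,5-dimethoxy-2-(4-methoxyphenyl)-6-methyl-4H-chromen-4-one | COc1ccc(-c2oc3c(O)c(O)c(C)c(OC)c3c(=O)c2OC)cc1
F16 | step 8 | 7-(benzyloxy)-8-hydroxy-3,5-dimethoxy-2-(4-methoxyphenyl)-6-methyl-4H-chromen-4-one | COc1ccc(-c2oc3c(O)c(OCc4ccccc4)c(C)c(OC)c3c(=O)c2OC)cc1
F17 | step 8 | 7-(benzyloxy)-3,5,8-trimethoxy-2-(4-methoxyphenyl)-6-methyl-4H-chromen-4-one | COc1ccc(-c2oc3c(OC)c(OCc4ccccc4)c(C)c(OC)c3c(=O)c2OC)cc1
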